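## Structural features

- **Ring system.** The target is a depsidone. Ring A carries a1 OMe, a2 H, a3 Me, a4 acyl carbon, a5 ether oxygen and a6 Me (lower-case locants keep ring A atoms apart from compound labels). Ring B carries B1 ether oxygen, B2 ester oxygen, B3 Me, B4 OH, B5 lactone carbonyl and B6 lactol carbon.
- **Joins.** The rings are tied twice, by the diaryl ether a5–O–B1 and the aryl ester a4–C(=O)–O–B2, and the two bridges close the central seven-membered dioxepinone. A five-membered hydroxylactone (a 3-hydroxyphthalide) is fused on the B5–B6 edge. The molecule therefore has four rings, and ring B has no hydrogen left.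
- **Stereocentre.** The lactol carbon is the only stereocentre, (R). It has no stereogenic neighbour to bias it, and as a cyclic acyl hemiacetal it can invert through the ring-opened formyl acid.
- **Fragile groups.** These are the aryl ester (hydroxide, alkoxide, hydride), the lactol (base, nucleophiles, oxidants, reductants) and the electron-rich, oxygen-laden ring B (oxidation to a quinone once two para hydroxyls are free).
- **Real difficulty.** Three problems stand out: six different substituents on ring B in one fixed order, an ether with four ortho substituents (a4, a6, B2, B6), and a configuration that lasts only while ring opening is suppressed.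
- **Feature used by the key step.** The para oxygens at B1 and B4 enclose B2–O and B3–Me. This four-carbon run is the ring of a squarate-derived cyclobutenone (C1→B1, C2→B2, C3→B3, C4→B4). B5 and B6, with their two one-carbon substituents, are the two carbons of a trisubstituted alkene attached at C4.

## Logic of the disconnections

**27 ⇒ 26.** The acetyl–oxygen bond on the lactol oxygen is cut. The stereocentre inverts through 24 whenever the lactol is free, so it is stored as an ester that cannot ring-open. Everything earlier can then be run without any stereochemical concern. The forward step must break the acyl C–O bond, not the C–O bond at the stereocentre, and must be neutral, cold and short.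

**26 ⇒ 25.** The same O–acyl bond is the one formed when the configuration is set. Because 25 racemises through 24, a selective acyl transfer can in principle convert all of it, not just half. The demand is that racemisation outruns acylation of the slow enantiomer and that the catalyst picks the (R)-form.

**25 ⇒ 23.** The lactol ring C–O bond (B5 carboxyl oxygen to lactol carbon) is cut, and the three acid-labile masks on B4, B5 and B6 are put back. Aldehyde and acid close spontaneously, so no ring-forming reagent is needed and one operation removes three groups. The seven-membered aryl ester and the a1 methyl ether must survive the acid.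

**23 ⇒ 22.** The ester bond C(=O)–O–B2 is cut, which opens the seven-membered ring. Once the ether stands, this closure is intramolecular and only the B2 hydroxyl can reach the acyl carbon. The demand is activation of a di-ortho-substituted acid under non-acidic conditions, with the lactol still masked so that it cannot compete as a nucleophile.

**22 ⇒ 21.** The benzyl–oxygen bond at B2 is restored. Hydrogenolysis is orthogonal to the acetal, the MOM ether and the tert-butyl ester, so B2–OH is freed alone. A Lewis-acid dealkylation would strip everything at once and expose the lactol too early.

**21 ⇒ 14 + 20.** The a5–O bond is cut, which splits the molecule into two arenes of similar size. B1–OH is the one free hydroxyl of 14, and the halide of 20 sits ortho to a carboxylate that can guide copper. This is the most demanding C–O bond of the route because four ortho substituents crowd it.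

**14 ⇒ 11 (key).** The B1–B6 bond is cut and ring B unfolds through 13 and 12 to a four-membered ring. A hexasubstituted benzene becomes a cyclobutenone in which every substituent already has its place. Only the connectivity of 11 and the sense of rotation on ring opening must be right.

**11 ⇒ 8.** The C3–CH3 bond is cut and the carbonyl is moved back by one position (1,3-transposition).
- The alkenyl group is installed first and the methyl group second, and this order is essential.
- If methyl were on the four-membered ring first, the carbonyl beside the methyl-bearing carbon would be conjugated with the alkoxy oxygen through the ring double bond. It would therefore be the unreactive vinylogous ester carbonyl.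
- A nucleophile would then take the carbonyl beside the alkoxy-bearing carbon, and B2 and B3 would come out exchanged.
- The forward step needs a methyl nucleophile that spares the ester, hence the tert-butyl ester.

**8 ⇒ 7 ⇒ 2 + 5.** The MOM–oxygen bond and then the C4–Cα bond are cut. The two carbonyls of 2 are equivalent, so this addition has no positional issue. The demand is an α-metallated enoate that adds 1,2 and keeps the acetal trans to the ring.

**5 ⇒ 3 and 2 ⇒ 1.** The alkyne–carboxyl bond and the two benzyl–oxygen bonds are cut. Both lead to catalogue compounds in one step each.

**20 ⇒ 18 ⇒ 16 ⇒ 15.** The a4–carboxyl bond, the a4–I bond and the a5–Br bond are cut in turn. An amino group at a4 directs bromine to a5, a position meta to the methoxy group that no direct substitution of the anisole would reach. The amino group is then exchanged for iodine and finally for the carboxyl. The last step must discriminate between iodine and bromine.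

## Other disconnections considered

Alternative 1: The lactol carbon is taken off B6, cutting the B6–C bond and the C–O bond of the five-membered ring.
- **Forward step.** The depsidone acid A2 (hydrogen at B6, methyl ether at B4) would be palladated at B6 by Pd(OAc)2 (divalent palladium) under direction of the B5 carboxylate. CO would insert, and with Ag2CO3 as oxidant the cyclic anhydride A1 would form.
- **In favour.** B6 stays hydrogen until late, so ring B is only pentasubstituted and the diaryl ether has three ortho substituents instead of four. On that point this plan is better than the chosen one. Site selectivity of the key step equals that of the chosen plan, because only one ortho C–H is available.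
- **Against.** A1 is one oxidation level too high. One of two very similar anhydride carbonyls, each flanked by an ortho oxygen, would have to be reduced once and no further, in the presence of a hydride-sensitive aryl ester. An error in position would put the hydroxyl-bearing carbon on B5. An electron-rich ortho-alkoxybenzoic acid heated with silver and palladium salts is also prone to protodecarboxylation, and the B4 methyl ether needs a separate Lewis-acid step.
- **Step economy.** Ring B must still be made by other means, and reduction and demethylation are added, so nothing is saved. The stereochemical endgame is the same in both plans.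

Alternative 2: The bonds a4–C(=O) and C(=O)–O–B2 are cut, so the ester carbon comes from CO.
- **Forward step.** Zerovalent palladium from Pd(OAc)2 and Xantphos would insert into the C–I bond of the iodo diaryl ether A4. CO would insert, and the B2 phenol would capture the acylpalladium to give the depsidone A3.
- **In favour.** No hindered carboxylic acid has to be activated, ring A needs no carboxyl group or protecting group during the ether synthesis, and the iodide could be introduced para to the methoxy group. On atom economy of the ring closure this plan is the better one.
- **Against.** Oxidative addition must occur at an electron-rich iodide flanked by an aryloxy and a methyl group. The acylpalladium must be taken by a hindered phenol in a seven-membered closure, in competition with hydrodehalogenation. Two free phenols are also exposed to base and metal.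
- **Comparison.** This cut solves neither hard problem, since the hexasubstituted ring B and the crowded ether remain. Without the ortho-carboxylate the copper coupling loses its internal ligand. The cut is compatible with the chosen key step and could replace steps 9 and 12, with about the same step count. The carbodiimide closure it would replace is the least worrying step of the chosen route, so the gain is small.

Alternative 3: Ring A is taken apart at a5–a6 and a3–a4.
- **Forward step.** The pyrone A6 (4-methoxy-3,6-dimethyl-2-pyranone) and the aryloxypropiolate A7 would undergo a Diels–Alder addition followed by loss of CO2. This gives the diaryl ether A5 with the ring A ester in place.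
- **In favour.** The crowded C–O bond is made on an sp carbon before ring A exists, so coupling two hindered arenes is avoided. On this point the alternative is clearly better than the chosen plan. The polarity also matches: the nucleophilic C3 of A6 meets the β-carbon of the propiolate, and CO2 loss makes the step irreversible.
- **Against.** A7 is a push–pull ynol ether of a very hindered phenol, hard to make and sensitive to water. The cycloaddition joins two fully substituted diene termini to a fully substituted alkyne and would need long heating well above the temperature of the chosen key step, with an acetal and a free phenol on board.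
- **Comparison.** Ring B must again come from elsewhere, so this plan supplements the chosen one rather than replacing it. It adds the syntheses of A6 and A7, which makes it longer. Both key steps are pericyclic and inherit their positional control, so they are equal on that score.

Key step: step 6

Assumption 1: the lactol carbon of 27 can invert through the open form 24, so the (R)-configuration is treated as kinetically held. It is fixed in the stable acetate 26 and released only in the last, cold and base-free step.

Assumption 2: compounds 1, 3 and 15 are taken as catalogue chemicals.

## Route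

Step 1
Reactants: 1 squaric acid (3,4-dihydroxycyclobut-3-ene-1,2-dione)
Product: 2 dibenzyl squarate (3,4-bis(benzyloxy)cyclobut-3-ene-1,2-dione)
Conditions: BnOH (4 equiv), toluene, reflux, azeotropic removal of water
Reagents that add atoms: benzyl alcohol, OCc1ccccc1
Why: Squaric acid is a strong vinylogous acid that catalyses its own Fischer-type esterification, and removal of water drives both hydroxyls to the vinylogous benzyl esters. Benzyl is chosen because the oxygen that ends at B2 can later be freed by hydrogenolysis without touching the acetal, MOM ether or tert-butyl ester.

Step 2
Reactants: 3 3,3-diethoxyprop-1-yne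
Product: 5 tert-butyl 4,4-diethoxybut-2-ynoate, via lithium acetylide 4 (not isolated)
Conditions: n-BuLi, THF, −78 °C; Boc2O, −78 to 0 °C
Reagents that add atoms: di-tert-butyl dicarbonate, CC(C)(C)OC(=O)OC(=O)OC(C)(C)C
Why: Deprotonation of the terminal alkyne and C-acylation of 4 by the dicarbonate is a standard alkoxycarbonylation of an acetylide. The tert-butyl ester is chosen because it resists MeLi in step 5 and falls in the same acid step as the acetal.

Step 3
Reactants: 5 tert-butyl 4,4-diethoxybut-2-ynoate; 2 dibenzyl squarate
Product: 7 tert-butyl (Z)-2-[2,3-bis(benzyloxy)-1-hydroxy-4-oxocyclobut-2-en-1-yl]-4,4-diethoxybut-2-enoate (racemic), via alkenylalane 6 (not isolated)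
Conditions: i-Bu2AlH, NMO, THF, 0 °C; then 2, 0 °C to rt; aq. potassium sodium tartrate
Reagents that add atoms: none
Why: Proposed new method: conjugate syn-hydroalumination of the ynoate by the amine-oxide-complexed hydride should give 6 with aluminium and the new hydrogen cis, and the Lewis-acidic aluminium should bind a carbonyl oxygen of 2 and deliver Cα through a closed six-membered transition state that reaches only the carbonyl carbon (1,2-addition), not the benzyloxy-bearing ring carbon. The closest known reaction type is the vinylalumination (reductive aldol) of aldehydes and activated ketones such as α-keto esters with α-alumino acrylates, which has not been shown on squarate esters. The two carbonyls of 2 are equivalent, and the new carbinol centre is racemic and is lost in step 6.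

Step 4
Reactants: 7 the tertiary alcohol from step 3
Product: 8 tert-butyl (Z)-2-[2,3-bis(benzyloxy)-1-(methoxymethoxy)-4-oxocyclobut-2-en-1-yl]-4,4-diethoxybut-2-enoate (racemic)
Conditions: MOMCl, i-Pr2NEt, CH2Cl2, 0 °C to reflux
Reagents that add atoms: chloromethyl methyl ether, COCCl
Why: The very reactive chloromethyl ether alkylates the tertiary alcohol under amine base, and no metal alkoxide is formed, which avoids retro-aldol cleavage. The MOM group blocks the carbinol oxygen for step 5 and becomes the protected B4 oxygen, so that after step 6 only B1–OH is free.

Step 5
Reactants: 8 the MOM ether from step 4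
Product: 11 tert-butyl (Z)-2-[3-(benzyloxy)-1-(methoxymethoxy)-2-methyl-4-oxocyclobut-2-en-1-yl]-4,4-diethoxybut-2-enoate (racemic; a 4-alkenyl-2-benzyloxy-4-(methoxymethoxy)-3-methylcyclobut-2-enone), via lithium alkoxide 9 (not isolated), via allylic trifluoroacetate 10 (not isolated)
Conditions: MeLi, THF, −78 °C; (CF3CO)2O, −78 °C; aq. NaHCO3, −78 °C to rt
Reagents that add atoms: methyllithium, [Li]C; water, O
Why: MeLi adds 1,2 to the only ring carbonyl, much faster at −78 °C than to the hindered tert-butyl ester. Trifluoroacetylation lets 10 ionise to an alkoxy-stabilised cyclobutenyl cation that water captures at the distal benzyloxy carbon, and loss of benzyl alcohol gives the transposed enone, a 1,3-carbonyl transposition known for O-protected squarate adducts. This order places methyl beside the carbinol carbon, whereas a 3-alkoxy-4-methylcyclobutenedione would be attacked at the carbonyl beside the alkoxy carbon (the one beside the methyl carbon being the vinylogous ester carbonyl) and B2 and B3 would be exchanged.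

Step 6
Reactants: 11 the 4-alkenylcyclobutenone from step 5
Product: 14 tert-butyl 4-(benzyloxy)-2-(diethoxymethyl)-3-hydroxy-6-(methoxymethoxy)-5-methylbenzoate, via dienylketene 12 (not isolated), via cyclohexadienone 13 (not isolated)
Conditions: toluene (0.02 M, degassed), 110 °C
Reagents that add atoms: none
Why: Heating breaks the C1–C4 bond of 11 in a conrotatory 4π electrocyclic opening to the dienylketene 12. The donor MOM-oxy group turns outward and the acceptor-bearing alkenyl group turns inward, so the alkene terminus comes within reach of the ketene carbon. Ring B is then closed by a disrotatory 6π electrocyclisation that forms the B1–B6 bond and gives 13, whose ring C–H enolises irreversibly to the phenol 14. The closest known reaction type is the thermal ring expansion of squarate-derived 4-alkenyl-4-oxycyclobutenones to hydroquinones and their monoethers. No stereocentre is created, since the racemic C4 of 11 and the transient sp3 carbon of 13 both vanish on aromatisation. The positional selectivity needed is wholly inherited from 11: ketene carbon→B1, benzyloxy carbon→B2, methyl carbon→B3, MOM-oxy carbon→B4, ester-bearing alkene carbon→B5, acetal-bearing alkene carbon→B6. The (Z)-alkene puts hydrogen rather than the acetal inside the closing triene, ring opening is reversible, and either alkene geometry would end in 14. Because the carbinol oxygen is protected, only B1–OH is free and no air-sensitive hydroquinone is formed.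

Step 7
Reactants: 15 4-methoxy-2,5-dimethylaniline
Product: 16 2-bromo-4-methoxy-3,6-dimethylaniline
Conditions: NBS, MeCN, 0 °C, dark
Reagents that add atoms: N-bromosuccinimide, O=C1CCC(=O)N1Br
Why: This is an electrophilic aromatic bromination in which the amino group is the strongest director. Its para position is blocked and only one ortho position is free, so bromine enters at the future a5, meta to the methoxy group.

Step 8
Reactants: 16 2-bromo-4-methoxy-3,6-dimethylaniline
Product: 18 3-bromo-4-iodo-1-methoxy-2,5-dimethylbenzene, via diazonium tosylate 17 (not isolated)
Conditions: NaNO2, p-TsOH·H2O, MeCN/H2O, 0–10 °C; KI, to rt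
Reagents that add atoms: potassium iodide, [K+].[I-]
Why: This is a Sandmeyer-type iodination in which diazotisation is followed by iodide, which needs no copper and tolerates two ortho substituents. The amino group has done its directing work and is exchanged for the halogen that reacts first in step 9.

Step 9
Reactants: 18 3-bromo-4-iodo-1-methoxy-2,5-dimethylbenzene
Product: 20 2-bromo-4-methoxy-3,6-dimethylbenzoic acid, via arylmagnesium chloride 19 (not isolated)
Conditions: i-PrMgCl·LiCl, THF, −40 °C; CO2 (g), −40 to 0 °C; aq. HCl
Reagents that add atoms: carbon dioxide, O=C=O
Why: Iodine–magnesium exchange is far faster than bromine–magnesium exchange, and at −40 °C the ortho-bromo arylmagnesium 19 should not eliminate to an aryne. Carboxylation of a hindered Grignard reagent with CO2 is reliable.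

Step 10
Reactants: 14 the ring B phenol from step 6; 20 2-bromo-4-methoxy-3,6-dimethylbenzoic acid
Product: 21 2-[2-(benzyloxy)-5-(tert-butoxycarbonyl)-6-(diethoxymethyl)-4-(methoxymethoxy)-3-methylphenoxy]-4-methoxy-3,6-dimethylbenzoic acid
Conditions: CuI (30 mol %), picolinic acid (60 mol %), K3PO4, DMSO, 100 °C, Ar; cold aq. NaH2PO4
Reagents that add atoms: none
Why: This is an Ullmann diaryl ether synthesis in which the ortho-carboxylate of 20 binds monovalent copper and brings it to the C–Br bond (the effect known for 2-halobenzoic acids), and the picolinate ligand is the one suited to hindered phenols. Compound 14 offers one free hydroxyl only, all its other groups are base-stable, and the carboxylate cannot be dealkylated by phenoxide as an ester might be.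

Step 11
Reactants: 21 the diaryl ether acid from step 10
Product: 22 2-[5-(tert-butoxycarbonyl)-6-(diethoxymethyl)-2-hydroxy-4-(methoxymethoxy)-3-methylphenoxy]-4-methoxy-3,6-dimethylbenzoic acid
Conditions: H2 (1 atm), Pd/C, EtOAc, rt
Reagents that add atoms: none
Why: Hydrogenolysis of the aryl benzyl ether under neutral conditions leaves the acetal, MOM ether, tert-butyl ester and diaryl ether untouched. Partial acetal hydrolysis by the free acid would be harmless, because step 13 leads to the same product.

Step 12
Reactants: 22 the hydroxy acid from step 11
Product: 23 protected depsidone (seven-membered lactone closed; B4 OMOM, B5 CO2t-Bu, B6 CH(OEt)2)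
Conditions: DCC, DMAP, CH2Cl2 (2 mM), rt
Reagents that add atoms: none
Why: This is a Steglich-type carbodiimide lactonisation (7-exo-trig), the usual way to close the depsidone ring. B2–OH is the only hydroxyl in the molecule and sits next to the activated acyl group, and the conditions are non-acidic.

Step 13
Reactants: 23 the protected depsidone
Product: 25 racemic lactol (rac-27), via formyl acid 24 (not isolated)
Conditions: TFA, CH2Cl2, H2O, 0 °C to rt
Reagents that add atoms: water, O
Why: Acidolysis removes the tert-butyl ester, the diethyl acetal and the MOM ether in one operation, while the hindered aryl ester and the a1 methyl ether are stable to this acid. The formyl acid 24 closes by 5-exo-trig addition of the carboxyl oxygen to the aldehyde, and with no facial bias the lactol is racemic.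

Step 14
Reactants: 25 racemic lactol
Product: 26 (R)-lactol acetate
Conditions: immobilised Burkholderia cepacia lipase, vinyl acetate, Et3N (10 mol %), toluene/THF, 40 °C
Reagents that add atoms: vinyl acetate, C=COC(C)=O
Why: This is a lipase-catalysed dynamic kinetic resolution, known for γ-hydroxybutenolide-type lactols: the enantiomers of 25 interconvert through achiral 24 (helped by the trace of amine) while the enzyme acetylates one of them irreversibly. The empirical size rule for lipases and secondary alcohols (arene side large, lactone-oxygen side medium) predicts the (R)-acetate, so the stereocentre is set by the enzyme pocket. Once acylated it can no longer ring-open, and the hydrogen-bonded, hindered B4 phenol should not be accepted.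

Step 15
Reactants: 26 (R)-lactol acetate
Product: 27 target, (R)-lactol
Conditions: immobilised Burkholderia cepacia lipase, n-BuOH, MTBE/THF, 0 °C; cold filtration and evaporation
Reagents that add atoms: none
Why: Lipase-catalysed alcoholysis breaks the acetyl C–O bond and not the bond at the stereocentre, so the configuration is retained. By microscopic reversibility the same enzyme prefers the (R)-acetate and leaves any (S)-acetate behind. The medium is neutral, cold and free of amine, which keeps ring opening to 24 slow.

## Compound list

1 | squaric acid | O=C1C(O)=C(O)C1=O | starting material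
2 | dibenzyl squarate | O=C1C(=O)C(OCc2ccccc2)=C1OCc1ccccc1 | intermediate
3 | 3,3-diethoxyprop-1-yne | C#CC(OCC)OCC | starting material
4 | lithium 3,3-diethoxyprop-1-ynide | [Li]C#CC(OCC)OCC | intermediate
5 | tert-butyl 4,4-diethoxybut-2-ynoate | CCOC(OCC)C#CC(=O)OC(C)(C)C | intermediate
6 | tert-butyl (E)-2-(diisobutylalumanyl)-4,4-diethoxybut-2-enoate | CC(C)C[Al](CC(C)C)/C(C(=O)OC(C)(C)C)=C/C(OCC)OCC | intermediate
7 | tert-butyl (Z)-2-[2,3-bis(benzyloxy)-1-hydroxy-4-oxocyclobut-2-en-1-yl]-4,4-diethoxybut-2-enoate, racemic | O=C1C(OCc2ccccc2)=C(OCc2ccccc2)C1(O)/C(C(=O)OC(C)(C)C)=C/C(OCC)OCC | intermediate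
8 | MOM ether of 7, racemic | O=C1C(OCc2ccccc2)=C(OCc2ccccc2)C1(OCOC)/C(C(=O)OC(C)(C)C)=C/C(OCC)OCC | intermediate
9 | lithium alkoxide from 1,2-addition of MeLi to 8 (mixture of diastereomers) | [Li+].[O-]C1(C)C(OCc2ccccc2)=C(OCc2ccccc2)C1(OCOC)/C(C(=O)OC(C)(C)C)=C/C(OCC)OCC | intermediate
10 | trifluoroacetate of the carbinol of 9 | CC1(OC(=O)C(F)(F)F)C(OCc2ccccc2)=C(OCc2ccccc2)C1(OCOC)/C(C(=O)OC(C)(C)C)=C/C(OCC)OCC | intermediate
11 | tert-butyl (Z)-2-[3-(benzyloxy)-1-(methoxymethoxy)-2-methyl-4-oxocyclobut-2-en-1-yl]-4,4-diethoxybut-2-enoate, racemic | O=C1C(OCc2ccccc2)=C(C)C1(OCOC)/C(C(=O)OC(C)(C)C)=C/C(OCC)OCC | intermediate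
12 | dienylketene (ketene arm and alkenyl arm cis on the central double bond, MOM-oxy outside) | O=C=C(OCc1ccccc1)/C(C)=C(OCOC)\C(C(=O)OC(C)(C)C)=C\C(OCC)OCC | intermediate
13 | 6-(diethoxymethyl)cyclohexa-2,4-dienone, racemic | O=C1C(OCc2ccccc2)=C(C)C(OCOC)=C(C(=O)OC(C)(C)C)C1C(OCC)OCC | intermediate
14 | tert-butyl 4-(benzyloxy)-2-(diethoxymethyl)-3-hydroxy-6-(methoxymethoxy)-5-methylbenzoate | Oc1c(OCc2ccccc2)c(C)c(OCOC)c(C(=O)OC(C)(C)C)c1C(OCC)OCC | intermediate
15 | 4-methoxy-2,5-dimethylaniline | COc1cc(C)c(N)cc1C | starting material
16 | 2-bromo-4-methoxy-3,6-dimethylaniline | COc1cc(C)c(N)c(Br)c1C | intermediate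
17 | 2-bromo-4-methoxy-3,6-dimethylbenzenediazonium tosylate | COc1cc(C)c([N+]#N)c(Br)c1C.Cc1ccc(cc1)S(=O)(=O)[O-] | intermediate
18 | 3-bromo-4-iodo-1-methoxy-2,5-dimethylbenzene | COc1cc(C)c(I)c(Br)c1C | intermediate
19 | (2-bromo-4-methoxy-3,6-dimethylphenyl)magnesium chloride | COc1cc(C)c([Mg]Cl)c(Br)c1C | intermediate
20 | 2-bromo-4-methoxy-3,6-dimethylbenzoic acid | COc1cc(C)c(C(=O)O)c(Br)c1C | intermediate
21 | diaryl ether acid, B2 O-benzyl | COc1cc(C)c(C(=O)O)c(Oc2c(OCc3ccccc3)c(C)c(OCOC)c(C(=O)OC(C)(C)C)c2C(OCC)OCC)c1C | intermediate
22 | diaryl ether hydroxy acid, B2 OH | COc1cc(C)c(C(=O)O)c(Oc2c(O)c(C)c(OCOC)c(C(=O)OC(C)(C)C)c2C(OCC)OCC)c1C | intermediate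
23 | protected depsidone | COc1cc(C)c2c(c1C)Oc1c(c(C)c(OCOC)c(C(=O)OC(C)(C)C)c1C(OCC)OCC)OC2=O | intermediate
24 | depsidone formyl acid (open form of the lactol) | COc1cc(C)c2c(c1C)Oc1c(c(C)c(O)c(C(=O)O)c1C=O)OC2=O | intermediate
25 | racemic lactol | COc1cc(C)c2c(c1C)Oc1c(c(C)c(O)c3c1C(O)OC3=O)OC2=O | intermediate
26 | (R)-lactol acetate | COc1cc(C)c2c(c1C)Oc1c(c(C)c(O)c3c1[C@H](OC(C)=O)OC3=O)OC2=O | intermediate
27 | target, (R)-lactol | COc1cc(C)c2c(c1C)Oc1c(c(C)c(O)c3c1[C@H](O)OC3=O)OC2=O | target

## Step count and least certain steps

Total: 15 steps. The longest linear sequence is 11 steps (steps 2–6 and 10–15 from 3). The sequence from 1 through step 1 has the same length, and the ring A branch adds 3 steps off the main line.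

**Step 3 (labelled step).**
- **Risk.** The alane may be too weak a nucleophile for a carbonyl that is also part of a vinylogous ester, so the addition may stall. It may also lose its geometry through the allenolate, or attack in the conjugate sense with loss of benzyloxide.
- **Fallback with known chemistry, from 5 and 2, back at 7.**
  - Pd(PPh3)4-catalysed syn-hydrostannation of 5 with Bu3SnH gives tert-butyl (E)-4,4-diethoxy-2-(tributylstannyl)but-2-enoate F1.
  - Iododestannylation with I2 gives, with retention, tert-butyl (E)-4,4-diethoxy-2-iodobut-2-enoate F2.
  - Iodine–magnesium exchange with i-PrMgCl·LiCl at −78 °C gives the alkenylmagnesium chloride F3.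
  - F3, like other Grignard reagents, adds 1,2 to the squarate 2 and gives 7 after quench.

**Step 6 (key step).**
- **Risk.** The closure may be slow, because the alkene terminus is both acceptor-substituted and branched. Long heating would then allow diversion of the ketene (dimerisation, capture by traces of water), loss of ethanol from the ortho-hydroxy acetal, or loss of isobutene from the ester.
- **Fallback, from 2, back at 14.** The B6 carbon is added after the ring is made.
  - Steps 3–5 are repeated with tert-butyl propiolate in place of 5. This gives the acrylate adduct F4, its MOM ether F5 and the methylcyclobutenone F6.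
  - The unsubstituted vinyl terminus of F6 should close more easily, to the phenol with hydrogen at B6, F7.
  - Magnesium-mediated ortho-formylation (MgCl2, Et3N, paraformaldehyde, MeCN, reflux) can only strike the single free ring position and gives the salicylaldehyde F8.
  - HC(OEt)3 with PPTS in EtOH returns to 14.

**Step 10.**
- **Risk.** Four ortho substituents may slow both the approach of copper to the C–Br bond and the C–O bond-forming elimination. Protodebromination and copper-promoted decarboxylation of 20 would then take over.
- **Fallback, from 20 and 14, back at 22.** This is a metal-free arylation with a trivalent iodine reagent, which tolerates ortho substituents on both partners.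
  - BnBr and K2CO3 convert 20 into benzyl 2-bromo-4-methoxy-3,6-dimethylbenzoate F9.
  - An aromatic Finkelstein reaction (CuI, NaI, trans-N,N'-dimethylcyclohexane-1,2-diamine, dioxane, 110 °C) gives the iodide F10.
  - mCPBA and p-TsOH followed by 1,3,5-trimethoxybenzene give the aryl(2,4,6-trimethoxyphenyl)iodonium tosylate F11.
  - F11 has no hydrogen ortho to iodine on either ring, so no aryne can form. With K2CO3 in toluene at 40 °C it should hand its ester-bearing, di-ortho-substituted aryl group to the phenoxide of 14, giving the diaryl ether benzyl ester F12.
  - The hydrogenolysis of step 11 removes both benzyl groups and gives 22.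

**Step 14.**
- **Risk.** The enzyme may refuse a poorly soluble lactol flanked by an aryloxy group. It may also show a low or opposite enantiopreference, or racemisation may lag behind acylation.
- **Fallback, from 25, back at 26.** Ac2O and pyridine give the racemic acetate F13, which is configurationally stable and is separated on a chiral stationary phase into 26 and the (S)-acetate F14. Mild acid hydrolysis returns F14 to 25, which racemises and is recycled.

**Step 15.**
- **Risk.** The liberated lactol may racemise through ring opening during the hours that the enzymatic alcoholysis needs, all the more so if the enzyme is sluggish in the cold.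
- **Fallback, from 25, back at 27.** The dynamic resolution is run with acetone oxime allyl carbonate as the donor, giving the allyl carbonate F15. F15 has the same spatial arrangement as 26 but is (S) by the sequence rule, because the carbonate oxygen now outranks the ring oxygen. Pd(PPh3)4 (zerovalent palladium) and dimedone in CH2Cl2 at −20 °C remove the allyl group within minutes. The weakly acidic scavenger keeps the leaving carbonic half-ester protonated, and decarboxylation leaves the C–O bond at the stereocentre untouched.

## Further compounds

F1 | step 3 | tert-butyl (E)-4,4-diethoxy-2-(tributylstannyl)but-2-enoate | CCCC[Sn](CCCC)(CCCC)/C(C(=O)OC(C)(C)C)=C/C(OCC)OCC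
F2 | step 3 | tert-butyl (E)-4,4-diethoxy-2-iodobut-2-enoate | I/C(C(=O)OC(C)(C)C)=C/C(OCC)OCC
F3 | step 3 | [(E)-1-(tert-butoxycarbonyl)-3,3-diethoxyprop-1-en-1-yl]magnesium chloride | Cl[Mg]/C(C(=O)OC(C)(C)C)=C/C(OCC)OCC
F4 | step 6 | tert-butyl 2-[2,3-bis(benzyloxy)-1-hydroxy-4-oxocyclobut-2-en-1-yl]acrylate, racemic | O=C1C(OCc2ccccc2)=C(OCc2ccccc2)C1(O)C(=C)C(=O)OC(C)(C)C
F5 | step 6 | MOM ether of F4, racemic | O=C1C(OCc2ccccc2)=C(OCc2ccccc2)C1(OCOC)C(=C)C(=O)OC(C)(C)C
F6 | step 6 | tert-butyl 2-[3-(benzyloxy)-1-(methoxymethoxy)-2-methyl-4-oxocyclobut-2-en-1-yl]acrylate, racemic | O=C1C(OCc2ccccc2)=C(C)C1(OCOC)C(=C)C(=O)OC(C)(C)C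
F7 | step 6 | tert-butyl 4-(benzyloxy)-5-hydroxy-2-(methoxymethoxy)-3-methylbenzoate | Oc1cc(C(=O)OC(C)(C)C)c(OCOC)c(C)c1OCc1ccccc1
F8 | step 6 | tert-butyl 4-(benzyloxy)-2-formyl-3-hydroxy-6-(methoxymethoxy)-5-methylbenzoate | Oc1c(C=O)c(C(=O)OC(C)(C)C)c(OCOC)c(C)c1OCc1ccccc1
F9 | step 10 | benzyl 2-bromo-4-methoxy-3,6-dimethylbenzoate | COc1cc(C)c(C(=O)OCc2ccccc2)c(Br)c1C
F10 | step 10 | benzyl 2-iodo-4-methoxy-3,6-dimethylbenzoate | COc1cc(C)c(C(=O)OCc2ccccc2)c(I)c1C
F11 | step 10 | [2-(benzyloxycarbonyl)-5-methoxy-3,6-dimethylphenyl](2,4,6-trimethoxyphenyl)iodonium tosylate | COc1cc(C)c(C(=O)OCc2ccccc2)c([I+]c2c(OC)cc(OC)cc2OC)c1C.Cc1ccc(cc1)S(=O)(=O)[O-]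
F12 | step 10 | benzyl ester of 21 | COc1cc(C)c(C(=O)OCc2ccccc2)c(Oc2c(OCc3ccccc3)c(C)c(OCOC)c(C(=O)OC(C)(C)C)c2C(OCC)OCC)c1C
F13 | step 14 | racemic lactol acetate | COc1cc(C)c2c(c1C)Oc1c(c(C)c(O)c3c1C(OC(C)=O)OC3=O)OC2=O
F14 | step 14 | (S)-lactol acetate | COc1cc(C)c2c(c1C)Oc1c(c(C)c(O)c3c1[C@@H](OC(C)=O)OC3=O)OC2=O
F15 | step 15 | lactol allyl carbonate, (S) by the sequence rule, same spatial arrangement as 26 | COc1cc(C)c2c(c1C)Oc1c(c(C)c(O)c3c1[C@H](OC(=O)OCC=C)OC3=O)OC2=O
A1 | alternative 1 | depsidone B5,B6 cyclic anhydride, B4 methyl ether | COc1cc(C)c2c(c1C)Oc1c(c(C)c(OC)c3c1C(=O)OC3=O)OC2=O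
A2 | alternative 1 | depsidone B5 carboxylic acid with hydrogen at B6, B4 methyl ether | COc1cc(C)c2c(c1C)Oc1cc(C(=O)O)c(OC)c(C)c1OC2=O
A3 | alternative 2 | depsidone with free B4 phenol, B5 methyl ester, B6 dimethyl acetal | COc1cc(C)c2c(c1C)Oc1c(c(C)c(O)c(C(=O)OC)c1C(OC)OC)OC2=O
A4 | alternative 2 | iodo diaryl ether with free B2 and B4 phenols | COc1cc(C)c(I)c(Oc2c(O)c(C)c(O)c(C(=O)OC)c2C(OC)OC)c1C
A5 | alternative 3 | diaryl ether with ring A benzyl ester and B2 benzyl ether | COc1cc(C)c(C(=O)OCc2ccccc2)c(Oc2c(OCc3ccccc3)c(C)c(O)c(C(=O)OC)c2C(OC)OC)c1C
A6 | alternative 3 | 4-methoxy-3,6-dimethyl-2H-pyran-2-one | COC1=C(C)C(=O)OC(C)=C1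
A7 | alternative 3 | benzyl 3-(aryloxy)propiolate of ring B | O=C(OCc1ccccc1)C#COc1c(OCc2ccccc2)c(C)c(O)c(C(=O)OC)c1C(OC)OC
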